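**Plan**

- Retrosynthesis (isoquinoline numbering): N2–C1 is opened first, C1 being carried as an ester carbon on C8a (lactam, then reduction). The benzene ring of the isoquinoline is then cut at C4a–C5 and C8–C8a into a 4‑naphthyl‑1,3‑dimethoxy‑1‑silyloxybutadiene and an (S)‑5‑aminohex‑2‑ynoate.
- Feature used: this ring carries oxygen at C6 and C8, hydrogen at C7, the naphthyl group at C5 and carbon at C4a and C8a, which is what a 1,1,3‑trioxygenated diene and an alkynoate leave behind after loss of methanol.
- The diene is traced through a β‑keto ester to (4,5‑dimethoxy‑7‑methylnaphthalen‑1‑yl)acetic acid and the naphthyl bromide, whose methyl‑bearing ring is cut by a toluate/crotonate annulation.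
- Forward: the second naphthalene ring is made first, then the isoquinoline benzene ring by Diels–Alder reaction and aromatization (which also creates the biaryl bond), and last the nitrogen ring by lactamization and reduction.
- Stereochemistry: C3 (S) comes from L‑alaninol; its cyclic sulfamidate is opened at CH2 by an acetylide and the centre is never touched again.

Key step: step 16

Remark: the biaryl axis (three ortho substituents plus the naphthalene peri position) should be configurationally stable; the target structure defines only C3, so the route fixes C3 as S and leaves the axis uncontrolled, and 26–31 are expected as pairs of atropo‑diastereomers that can be separated at the end if one is wanted.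

**Route**

Step 1
Reactants: 1 2-methoxy-6-methylbenzoic acid
Product: 2 3-bromo-6-methoxy-2-methylbenzoic acid
Conditions: Br2, AcOH, 20 °C
Reagents that add atoms: bromine, BrBr
Why: Electrophilic aromatic bromination should occur para to the methoxy group and ortho to the methyl group, the position activated by both donors and meta to the acid.

Step 2
Reactants: 2 3-bromo-6-methoxy-2-methylbenzoic acid
Product: 3 ethyl 3-bromo-6-methoxy-2-methylbenzoate
Conditions: EtI, K2CO3, DMF, 20 °C
Reagents that add atoms: iodoethane, CCI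
Why: SN2 O‑alkylation of the carboxylate avoids the slow Fischer esterification of a 2,6‑disubstituted benzoic acid.

Step 3
Reactants: 3 ethyl 3-bromo-6-methoxy-2-methylbenzoate; 4 ethyl (E)-but-2-enoate (ethyl crotonate)
Product: 6 (±)-5-bromo-8-methoxy-3-methyl-3,4-dihydronaphthalen-1(2H)-one, via keto ester 5 (not isolated)
Conditions: LiN(i-Pr)2 (2.1 equiv), THF, −78 °C; 4, −78 °C → 20 °C; then 6 M aq. HCl–AcOH, 100 °C (THF distilled off)
Reagents that add atoms: none
Why: Staunton–Weinreb toluate annulation (lateral lithiation of the ortho‑methyl group, Michael addition to the crotonate, Dieckmann‑type acylation of the ester enolate) closes the ring, and acidic hydrolysis–decarboxylation of β‑keto ester 5 leaves the tetralone, whose C3 centre is racemic and is erased in step 4.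

Step 4
Reactants: 6 (±)-5-bromo-8-methoxy-3-methyl-3,4-dihydronaphthalen-1(2H)-one
Product: 8 5-bromo-8-methoxy-3-methylnaphthalen-1-ol, via bromo ketone 7 (not isolated)
Conditions: PhNMe3Br3, THF, 0 → 20 °C; evaporation; LiBr, Li2CO3, DMF, 120 °C
Reagents that add atoms: none
Why: α‑Bromination of the ketone and base‑mediated dehydrobromination give an enone that tautomerizes to the naphthol, a dehydrogenation that leaves the aryl bromide intact.

Step 5
Reactants: 8 5-bromo-8-methoxy-3-methylnaphthalen-1-ol
Product: 9 1-bromo-4,5-dimethoxy-7-methylnaphthalene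
Conditions: MeI, K2CO3, DMF, 50 °C
Reagents that add atoms: iodomethane, CI
Why: Williamson etherification of the peri‑hydrogen‑bonded naphthol in a polar aprotic solvent.

Step 6
Reactants: 9 1-bromo-4,5-dimethoxy-7-methylnaphthalene
Product: 11 2-(4,5-dimethoxy-7-methylnaphthalen-1-yl)acetic acid, via ethyl ester 10 (not isolated)
Conditions: BrZnCH2CO2Et, Pd2(dba)3 (cat.), XPhos, THF, 65 °C; then LiOH, MeOH–H2O, 50 °C; aq. HCl
Reagents that add atoms: (2-ethoxy-2-oxoethyl)zinc bromide, CCOC(=O)C[Zn]Br; lithium hydroxide, [Li+].[OH-]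
Why: Negishi‑type coupling of the aryl bromide with the Reformatsky zinc enolate (zerovalent palladium with a bulky biaryl phosphine accepts hindered, electron‑rich bromides) is followed by saponification in the same flask, so the acid can be purified by extraction.

Step 7
Reactants: 11 2-(4,5-dimethoxy-7-methylnaphthalen-1-yl)acetic acid; 12 2,2-dimethyl-1,3-dioxane-4,6-dione (Meldrum's acid)
Product: 14 methyl 4-(4,5-dimethoxy-7-methylnaphthalen-1-yl)-3-oxobutanoate, via acyl Meldrum's acid 13 (not isolated)
Conditions: EDC·HCl, DMAP, CH2Cl2, 0 → 20 °C; aq. KHSO4 wash, evaporation; MeOH, 65 °C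
Reagents that add atoms: methanol, CO
Why: Carbodiimide‑mediated C‑acylation of Meldrum's acid and methanolysis with loss of acetone and CO2 is the standard two‑carbon homologation of an acid to a β‑keto ester.

Step 8
Reactants: 14 methyl 4-(4,5-dimethoxy-7-methylnaphthalen-1-yl)-3-oxobutanoate
Product: 15 methyl (2E)-4-(4,5-dimethoxy-7-methylnaphthalen-1-yl)-3-methoxybut-2-enoate
Conditions: HC(OMe)3, H2SO4 (cat.), MeOH, 20 → 50 °C
Reagents that add atoms: trimethyl orthoformate, COC(OC)OC
Why: Acid‑catalysed ketalization by the orthoformate and loss of methanol should give the conjugated (E)‑β‑methoxy enoate, and any β,γ‑unsaturated isomer converges to the same dienolate in step 9.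

Step 9
Reactants: 15 methyl (2E)-4-(4,5-dimethoxy-7-methylnaphthalen-1-yl)-3-methoxybut-2-enoate
Product: 16 {[(3Z)-1,3-dimethoxy-4-(4,5-dimethoxy-7-methylnaphthalen-1-yl)buta-1,3-dien-1-yl]oxy}trimethylsilane
Conditions: LiN(i-Pr)2, THF, −78 °C; TMSCl, −78 → 20 °C; hexane, filtration under argon, used crude
Reagents that add atoms: chlorotrimethylsilane, C[Si](C)(C)Cl
Why: γ‑Deprotonation of the vinylogous ester and O‑silylation of the dienolate is the standard preparation of Brassard‑type dienes, and the naphthyl group should take the outer position on C4, away from the ketene acetal terminus, which gives the (3Z) geometry an s‑cis diene needs.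

Step 10
Reactants: 17 (2S)-2-aminopropan-1-ol (L-alaninol)
Product: 18 tert-butyl N-[(2S)-1-hydroxypropan-2-yl]carbamate
Conditions: Boc2O, CH2Cl2, 0 → 20 °C
Reagents that add atoms: di-tert-butyl dicarbonate, CC(C)(C)OC(=O)OC(=O)OC(C)(C)C
Why: Chemoselective N‑acylation of the amine in the presence of the primary alcohol.

Step 11
Reactants: 18 tert-butyl N-[(2S)-1-hydroxypropan-2-yl]carbamate
Product: 19 tert-butyl (4S)-4-methyl-1,2,3-oxathiazolidine-3-carboxylate 2-oxide
Conditions: SOCl2, pyridine, MeCN, −40 → 0 °C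
Reagents that add atoms: thionyl chloride, ClS(Cl)=O
Why: Cyclization of the N‑Boc amino alcohol with thionyl chloride gives the five‑membered cyclic sulfamidite, whose two sulfur epimers become one compound on oxidation.

Step 12
Reactants: 19 tert-butyl (4S)-4-methyl-1,2,3-oxathiazolidine-3-carboxylate 2-oxide
Product: 20 tert-butyl (4S)-4-methyl-1,2,3-oxathiazolidine-3-carboxylate 2,2-dioxide
Conditions: RuCl3·xH2O (cat.), NaIO4, MeCN–H2O, 0 °C
Reagents that add atoms: sodium periodate, [Na+].[O-]I(=O)(=O)=O
Why: Catalytic RuO4 oxidation at sulfur gives the cyclic sulfamidate, the standard activation of a 1,2‑amino alcohol as a carbon electrophile.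

Step 13
Reactants: 20 tert-butyl (4S)-4-methyl-1,2,3-oxathiazolidine-3-carboxylate 2,2-dioxide
Product: 22 tert-butyl N-[(2S)-5-(trimethylsilyl)pent-4-yn-2-yl]carbamate, via N-sulfate 21 (not isolated)
Conditions: Me3SiC≡CH, n-BuLi, THF, −78 °C; 20, −78 → 20 °C; then 1 M aq. HCl, 20 °C
Reagents that add atoms: ethynyltrimethylsilane, C#C[Si](C)(C)C
Why: SN2 opening of the cyclic sulfamidate at the primary C–O carbon by the lithium acetylide and mild acid hydrolysis of the N‑sulfate form the C–C bond without involving the stereocentre.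

Step 14
Reactants: 22 tert-butyl N-[(2S)-5-(trimethylsilyl)pent-4-yn-2-yl]carbamate
Product: 23 tert-butyl N-[(2S)-pent-4-yn-2-yl]carbamate
Conditions: K2CO3 (cat.), MeOH, 20 °C
Reagents that add atoms: none
Why: Base‑catalysed methanolysis of the alkynyl–silicon bond.

Step 15
Reactants: 23 tert-butyl N-[(2S)-pent-4-yn-2-yl]carbamate
Product: 24 methyl (5S)-5-[(tert-butoxycarbonyl)amino]hex-2-ynoate
Conditions: n-BuLi (2.1 equiv), THF, −78 °C; ClCO2Me, −78 °C; aq. NH4Cl
Reagents that add atoms: methyl chloroformate, COC(=O)Cl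
Why: Double deprotonation (N–H and alkyne C–H) and acylation of the more nucleophilic acetylide carbon with the chloroformate at low temperature give the ynoate.

Step 16
Reactants: 16 {[(3Z)-1,3-dimethoxy-4-(4,5-dimethoxy-7-methylnaphthalen-1-yl)buta-1,3-dien-1-yl]oxy}trimethylsilane; 24 methyl (5S)-5-[(tert-butoxycarbonyl)amino]hex-2-ynoate
Product: 27 methyl 2-[(2S)-2-(tert-butoxycarbonylamino)propyl]-6-hydroxy-4-methoxy-3-(4,5-dimethoxy-7-methylnaphthalen-1-yl)benzoate, via cycloadduct 25 (not isolated), via silyl ether 26 (not isolated)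
Conditions: 16 (2.5 equiv), toluene, 120 °C, sealed tube; then 1 M aq. HCl–THF, 0 °C
Reagents that add atoms: none
Why: Electron‑rich diene 16 and ynoate 24 should combine in a normal‑demand [4+2] cycloaddition that is concerted but strongly asynchronous (at the limit a vinylogous Mukaiyama–Michael addition followed by ring closure): C4 of the diene bonds to the ynoate β‑carbon (future C4a–C5) and the ketene acetal carbon to the α‑carbon (future C8–C8a), giving 1,4‑cyclohexadiene 25, which aromatizes by 1,4‑elimination of methanol to silyl ether 26, cleaved to phenol 27 in the acidic work‑up. The closest known reaction type is the Diels–Alder/aromatization of Brassard‑type 1,3‑dialkoxy‑1‑silyloxybutadienes with acetylenic esters to salicylates, which for β‑alkyl ynoates calls for heating of this order. The benzene ring closes in an intermolecular [4+2] mode from four diene carbons and two alkyne carbons (formally a 6‑exo‑trig closure of the second bond if the process is stepwise). No lasting stereocentre is formed: the two sp3 carbons of 25 vanish on aromatization, the biaryl axis arises only then and is not controlled, and the (S) centre of 24 is remote and untouched. The step needs regioselectivity, which polarity matching secures (largest HOMO coefficient at the naphthyl‑bearing diene terminus, largest LUMO coefficient at the ynoate β‑carbon), and a reactive s‑cis diene, which the (3Z) geometry with the naphthyl group pointing outward secures; excess 16 covers adventitious N‑silylation of the carbamate, and aromatization by loss of silanol instead of methanol would only anticipate step 17.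

Step 17
Reactants: 27 methyl 2-[(2S)-2-(tert-butoxycarbonylamino)propyl]-6-hydroxy-4-methoxy-3-(4,5-dimethoxy-7-methylnaphthalen-1-yl)benzoate
Product: 28 methyl 2-[(2S)-2-(tert-butoxycarbonylamino)propyl]-4,6-dimethoxy-3-(4,5-dimethoxy-7-methylnaphthalen-1-yl)benzoate
Conditions: MeI, K2CO3, DMF, 40 °C
Reagents that add atoms: iodomethane, CI
Why: Williamson methylation of the salicylate phenol, with a carbonate base too weak to deprotonate the carbamate N–H.

Step 18
Reactants: 28 methyl 2-[(2S)-2-(tert-butoxycarbonylamino)propyl]-4,6-dimethoxy-3-(4,5-dimethoxy-7-methylnaphthalen-1-yl)benzoate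
Product: 30 (3S)-6,8-dimethoxy-5-(4,5-dimethoxy-7-methylnaphthalen-1-yl)-3-methyl-3,4-dihydroisoquinolin-1(2H)-one, via amino ester 29 (not isolated)
Conditions: CF3CO2H–CH2Cl2 (1:4), 0 °C; evaporation; Et3N, MeOH, 65 °C
Reagents that add atoms: none
Why: Acidolysis of the Boc group and 6‑exo‑trig aminolysis of the neighbouring ester close the lactam, and the C3 centre carries no acidic hydrogen and cannot epimerize.

Step 19
Reactants: 30 (3S)-6,8-dimethoxy-5-(4,5-dimethoxy-7-methylnaphthalen-1-yl)-3-methyl-3,4-dihydroisoquinolin-1(2H)-one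
Product: 31 (3S)-6,8-dimethoxy-5-(4,5-dimethoxy-7-methylnaphthalen-1-yl)-3-methyl-1,2,3,4-tetrahydroisoquinoline
Conditions: LiAlH4, THF, 65 °C; Fieser work-up
Reagents that add atoms: none
Why: Hydride reduction of the secondary lactam to the amine (amide‑to‑amine reduction) leaves aryl ethers and the C3 centre unchanged.

**Compound list**

1 | 2-methoxy-6-methylbenzoic acid | Cc1cccc(OC)c1C(=O)O | starting material
2 | 3-bromo-6-methoxy-2-methylbenzoic acid | Cc1c(Br)ccc(OC)c1C(=O)O | intermediate
3 | ethyl 3-bromo-6-methoxy-2-methylbenzoate | CCOC(=O)c1c(C)c(Br)ccc1OC | intermediate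
4 | ethyl (E)-but-2-enoate (ethyl crotonate) | CCOC(=O)/C=C/C | starting material
5 | ethyl (±)-5-bromo-8-methoxy-3-methyl-1-oxo-1,2,3,4-tetrahydronaphthalene-2-carboxylate (keto/enol and diastereomer mixture) | CCOC(=O)C1C(C)Cc2c(Br)ccc(OC)c2C1=O | intermediate
6 | (±)-5-bromo-8-methoxy-3-methyl-3,4-dihydronaphthalen-1(2H)-one | CC1CC(=O)c2c(OC)ccc(Br)c2C1 | intermediate
7 | 2,5-dibromo-8-methoxy-3-methyl-3,4-dihydronaphthalen-1(2H)-one (racemic, both diastereomers) | CC1Cc2c(Br)ccc(OC)c2C(=O)C1Br | intermediate
8 | 5-bromo-8-methoxy-3-methylnaphthalen-1-ol | Cc1cc(O)c2c(OC)ccc(Br)c2c1 | intermediate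
9 | 1-bromo-4,5-dimethoxy-7-methylnaphthalene | COc1ccc(Br)c2cc(C)cc(OC)c12 | intermediate
10 | ethyl 2-(4,5-dimethoxy-7-methylnaphthalen-1-yl)acetate | CCOC(=O)Cc1ccc(OC)c2c(OC)cc(C)cc12 | intermediate
11 | 2-(4,5-dimethoxy-7-methylnaphthalen-1-yl)acetic acid | OC(=O)Cc1ccc(OC)c2c(OC)cc(C)cc12 | intermediate
12 | 2,2-dimethyl-1,3-dioxane-4,6-dione (Meldrum's acid) | CC1(C)OC(=O)CC(=O)O1 | starting material
13 | 5-[2-(4,5-dimethoxy-7-methylnaphthalen-1-yl)-1-hydroxyethylidene]-2,2-dimethyl-1,3-dioxane-4,6-dione | CC1(C)OC(=O)C(=C(O)Cc2ccc(OC)c3c(OC)cc(C)cc23)C(=O)O1 | intermediate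
14 | methyl 4-(4,5-dimethoxy-7-methylnaphthalen-1-yl)-3-oxobutanoate | COC(=O)CC(=O)Cc1ccc(OC)c2c(OC)cc(C)cc12 | intermediate
15 | methyl (2E)-4-(4,5-dimethoxy-7-methylnaphthalen-1-yl)-3-methoxybut-2-enoate | COC(=O)/C=C(/OC)Cc1ccc(OC)c2c(OC)cc(C)cc12 | intermediate
16 | {[(3Z)-1,3-dimethoxy-4-(4,5-dimethoxy-7-methylnaphthalen-1-yl)buta-1,3-dien-1-yl]oxy}trimethylsilane (ketene acetal geometry not defined) | COC(O[Si](C)(C)C)=C/C(OC)=C/c1ccc(OC)c2c(OC)cc(C)cc12 | intermediate
17 | (2S)-2-aminopropan-1-ol (L-alaninol) | C[C@H](N)CO | starting material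
18 | tert-butyl N-[(2S)-1-hydroxypropan-2-yl]carbamate | C[C@H](NC(=O)OC(C)(C)C)CO | intermediate
19 | tert-butyl (4S)-4-methyl-1,2,3-oxathiazolidine-3-carboxylate 2-oxide (both sulfur epimers) | C[C@H]1COS(=O)N1C(=O)OC(C)(C)C | intermediate
20 | tert-butyl (4S)-4-methyl-1,2,3-oxathiazolidine-3-carboxylate 2,2-dioxide | C[C@H]1COS(=O)(=O)N1C(=O)OC(C)(C)C | intermediate
21 | lithium N-(tert-butoxycarbonyl)-N-[(2S)-5-(trimethylsilyl)pent-4-yn-2-yl]sulfamate | C[C@@H](CC#C[Si](C)(C)C)N(C(=O)OC(C)(C)C)S(=O)(=O)[O-].[Li+] | intermediate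
22 | tert-butyl N-[(2S)-5-(trimethylsilyl)pent-4-yn-2-yl]carbamate | C[C@@H](CC#C[Si](C)(C)C)NC(=O)OC(C)(C)C | intermediate
23 | tert-butyl N-[(2S)-pent-4-yn-2-yl]carbamate | C[C@@H](CC#C)NC(=O)OC(C)(C)C | intermediate
24 | methyl (5S)-5-[(tert-butoxycarbonyl)amino]hex-2-ynoate | COC(=O)C#CC[C@H](C)NC(=O)OC(C)(C)C | intermediate
25 | methyl 2-[(2S)-2-(tert-butoxycarbonylamino)propyl]-4,6-dimethoxy-3-(4,5-dimethoxy-7-methylnaphthalen-1-yl)-6-(trimethylsilyloxy)cyclohexa-1,4-diene-1-carboxylate (mixture at the two ring sp3 carbons) | COC(=O)C1=C(C[C@H](C)NC(=O)OC(C)(C)C)C(c2ccc(OC)c3c(OC)cc(C)cc23)C(OC)=CC1(OC)O[Si](C)(C)C | intermediate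
26 | methyl 2-[(2S)-2-(tert-butoxycarbonylamino)propyl]-4-methoxy-3-(4,5-dimethoxy-7-methylnaphthalen-1-yl)-6-(trimethylsilyloxy)benzoate | COC(=O)c1c(O[Si](C)(C)C)cc(OC)c(-c2ccc(OC)c3c(OC)cc(C)cc23)c1C[C@H](C)NC(=O)OC(C)(C)C | intermediate
27 | methyl 2-[(2S)-2-(tert-butoxycarbonylamino)propyl]-6-hydroxy-4-methoxy-3-(4,5-dimethoxy-7-methylnaphthalen-1-yl)benzoate | COC(=O)c1c(O)cc(OC)c(-c2ccc(OC)c3c(OC)cc(C)cc23)c1C[C@H](C)NC(=O)OC(C)(C)C | intermediate
28 | methyl 2-[(2S)-2-(tert-butoxycarbonylamino)propyl]-4,6-dimethoxy-3-(4,5-dimethoxy-7-methylnaphthalen-1-yl)benzoate | COC(=O)c1c(OC)cc(OC)c(-c2ccc(OC)c3c(OC)cc(C)cc23)c1C[C@H](C)NC(=O)OC(C)(C)C | intermediate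
29 | methyl 2-[(2S)-2-aminopropyl]-4,6-dimethoxy-3-(4,5-dimethoxy-7-methylnaphthalen-1-yl)benzoate (trifluoroacetate salt in the flask) | COC(=O)c1c(OC)cc(OC)c(-c2ccc(OC)c3c(OC)cc(C)cc23)c1C[C@H](C)N | intermediate
30 | (3S)-6,8-dimethoxy-5-(4,5-dimethoxy-7-methylnaphthalen-1-yl)-3-methyl-3,4-dihydroisoquinolin-1(2H)-one | COc1cc(OC)c(-c2ccc(OC)c3c(OC)cc(C)cc23)c2c1C(=O)N[C@@H](C)C2 | intermediate
31 | (3S)-6,8-dimethoxy-5-(4,5-dimethoxy-7-methylnaphthalen-1-yl)-3-methyl-1,2,3,4-tetrahydroisoquinoline | COc1cc(OC)c(-c2ccc(OC)c3c(OC)cc(C)cc23)c2c1CN[C@@H](C)C2 | target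

**Step count and risks**

Total steps: 19. Longest linear sequence: 13 steps (steps 1–9, then 16–19); the alkynoate branch (steps 10–15) is six steps.

Steps most likely to fail:

1. Step 16 (with the diene from step 9). Bond formation at the naphthyl‑bearing diene terminus may be so slow that thermal decomposition or protodesilylation of 16 outruns the cycloaddition, or the diene may not be obtained in the reactive geometry. Fallback: the aryl–aryl bond is made by cross‑coupling after the ring is built, setting out from 24 and 9 and returning at 28. Ynoate 24 is heated with commercial 1,3‑dimethoxy‑1‑(trimethylsilyloxy)buta‑1,3‑diene (toluene, 110 °C, then dilute HCl) to give methyl 2-[(2S)-2-(tert-butoxycarbonylamino)propyl]-6-hydroxy-4-methoxybenzoate F1. Methylation (MeI, K2CO3) gives methyl 2-[(2S)-2-(tert-butoxycarbonylamino)propyl]-4,6-dimethoxybenzoate F2. NBS in MeCN should brominate para to the 6‑methoxy group, next to the side chain, to give methyl 3-bromo-2-[(2S)-2-(tert-butoxycarbonylamino)propyl]-4,6-dimethoxybenzoate F3. In parallel, bromide 9 is converted (n-BuLi, B(Oi-Pr)3, then aqueous acid) into (4,5-dimethoxy-7-methylnaphthalen-1-yl)boronic acid F4. Suzuki–Miyaura coupling of F3 with F4 (Pd(OAc)2, SPhos, K3PO4, toluene–water, 100 °C) then gives 28.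

2. Step 3. Lateral lithiation next to the bromine may be eroded by ring metalation and halide loss, and the toluate anion may self‑condense or oligomerize the crotonate. Fallback: the halogen is introduced after the carbocycle is built, setting out from 1 and returning at 6. Acid 1 is esterified (EtI, K2CO3) to ethyl 2-methoxy-6-methylbenzoate F5. The same annulation with 4 gives ethyl (±)-8-methoxy-3-methyl-1-oxo-1,2,3,4-tetrahydronaphthalene-2-carboxylate F6, and acidic decarboxylation gives (±)-8-methoxy-3-methyl-3,4-dihydronaphthalen-1(2H)-one F7. NBS in MeCN then brominates the ring para to the methoxy group to give 6.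

3. Step 15. The dilithiated carbamate may be acylated on nitrogen, or a second acetylide may add to the ynoate as it forms. Fallback: the ester is introduced under neutral conditions by palladium‑catalysed oxidative methoxycarbonylation of the terminal alkyne (PdCl2 cat., CuCl2, NaOAc, CO at 1 atm, MeOH, 20 °C), which sets out from 23 and returns directly at 24 without a new intermediate.

**Further compounds**

F1 | step 16 | methyl 2-[(2S)-2-(tert-butoxycarbonylamino)propyl]-6-hydroxy-4-methoxybenzoate | COC(=O)c1c(O)cc(OC)cc1C[C@H](C)NC(=O)OC(C)(C)C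
F2 | step 16 | methyl 2-[(2S)-2-(tert-butoxycarbonylamino)propyl]-4,6-dimethoxybenzoate | COC(=O)c1c(OC)cc(OC)cc1C[C@H](C)NC(=O)OC(C)(C)C
F3 | step 16 | methyl 3-bromo-2-[(2S)-2-(tert-butoxycarbonylamino)propyl]-4,6-dimethoxybenzoate | COC(=O)c1c(OC)cc(OC)c(Br)c1C[C@H](C)NC(=O)OC(C)(C)C
F4 | step 16 | (4,5-dimethoxy-7-methylnaphthalen-1-yl)boronic acid | COc1ccc(B(O)O)c2cc(C)cc(OC)c12
F5 | step 3 | ethyl 2-methoxy-6-methylbenzoate | CCOC(=O)c1c(C)cccc1OC
F6 | step 3 | ethyl (±)-8-methoxy-3-methyl-1-oxo-1,2,3,4-tetrahydronaphthalene-2-carboxylate | CCOC(=O)C1C(C)Cc2cccc(OC)c2C1=O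
F7 | step 3 | (±)-8-methoxy-3-methyl-3,4-dihydronaphthalen-1(2H)-one | CC1CC(=O)c2c(OC)cccc2C1
F0 | step 15 | none | none
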